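## Retrosynthetic overview

- **Feature:** on ring A the ether oxygen O1 (on C8a) stands ortho to C4a. C4 with its ring D aryl group is therefore the exocyclic carbon of an o-quinone methide of ring A. C3 bears the oxygen of an α-hydroxy ketone whose carbonyl carbon is C2 and whose aryl group is ring B.
- **End game:** six aryl benzyl ethers are cleaved last. Before that, the stilbene C=C is attached to a ring D bromide by a Heck reaction with 3,4-bis(benzyloxy)styrene.
- **C2:** the C2–H bond comes from silane reduction of a C2 hemiketal, which places ring B trans to the C3 hydroxyl.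
- **Key cut:** the hemiketal is cut at C3–C4 and O1–C2 into the ring A/ring D o-quinone methide and 2-hydroxy-1-[4-(benzyloxy)phenyl]ethanone. The methide is released by base from the sulfone of the benzhydrol, which is made from a ring D arylmagnesium and a ring A salicylaldehyde.
- **Ring order:** rings A, B, D and the catechol ring are bought as such, and ring C is the only ring formed, in the key step.

Key step: step 7

Assumption: the sense of induction on this untried acceptor cannot be read from precedent, so the ProPhenol enantiomer (both are equally available) is chosen in a pilot run to deliver the 3S,4S series.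

## Route

Step 1
Reactants: 1 5-bromoresorcinol
Product: 2 1,3-bis(benzyloxy)-5-bromobenzene
Conditions: BnBr (2.3 equiv), K2CO3 (3 equiv), DMF, 50 °C
Reagents that add atoms: benzyl bromide, BrCc1ccccc1
Why: Williamson ether synthesis in which both phenoxides are alkylated under carbonate conditions while the aryl bromide stays inert.

Step 2
Reactants: 2 1,3-bis(benzyloxy)-5-bromobenzene
Product: 3 1,5-bis(benzyloxy)-3-bromo-2-iodobenzene
Conditions: NIS (1.05 equiv), MeCN, 0 °C → rt, dark
Reagents that add atoms: N-iodosuccinimide, O=C1CCC(=O)N1I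
Why: Electrophilic aromatic iodination at the carbon para to one ether and ortho to the other (next to bromine), which is the usual site of halogenation and formylation in 3,5-dialkoxybromobenzenes.

Step 3
Reactants: 3 1,5-bis(benzyloxy)-3-bromo-2-iodobenzene; 4 4-(benzyloxy)-2-hydroxybenzaldehyde
Product: 7 rac-5-(benzyloxy)-2-{[2,4-bis(benzyloxy)-6-bromophenyl](hydroxy)methyl}phenol, via arylmagnesium chloride 5 (not isolated), via sodium phenolate 6 (not isolated)
Conditions: 3 (1.2 equiv), iPrMgCl·LiCl (1.2 equiv), THF, −20 °C; separately 4, NaH (1.05 equiv), THF, 0 °C; combined at −20 → 0 °C; sat. aq NH4Cl, 0 °C; Et3N-deactivated silica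
Reagents that add atoms: none
Why: Halogen–magnesium exchange with iPrMgCl·LiCl takes iodine far faster than bromine and gives an ortho-bromoarylmagnesium that does not collapse to an aryne below 0 °C; its 1,2-addition to the pre-deprotonated salicylaldehyde is the standard entry to o-hydroxybenzhydrols and avoids the regioisomers and triarylmethanes of a phenoxide hydroxyalkylation; the carbinol centre is racemic and is erased in step 7.

Step 4
Reactants: 7 rac-5-(benzyloxy)-2-{[2,4-bis(benzyloxy)-6-bromophenyl](hydroxy)methyl}phenol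
Product: 8 rac-5-(benzyloxy)-2-{[2,4-bis(benzyloxy)-6-bromophenyl](4-methylbenzenesulfonyl)methyl}phenol
Conditions: p-TolSO2H (1.3 equiv, freshly liberated from p-TolSO2Na), CH2Cl2, 0 °C → rt
Reagents that add atoms: p-toluenesulfinic acid, Cc1ccc(cc1)S(=O)O
Why: SN1-type substitution (the usual preparation of 2-(sulfonylmethyl)phenols) in which the sulfinic acid ionises the doubly activated benzhydrol and sulfur captures the cation, which replaces a hydroxide leaving group that needs acid and releases water by one that leaves under mild base, and gives a storable form of a very acid-sensitive alcohol.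

Step 5
Reactants: 9 1-[4-(benzyloxy)phenyl]ethanone
Product: 10 1-[4-(benzyloxy)phenyl]-2-bromoethanone
Conditions: CuBr2 (2.0 equiv), EtOAc/CHCl3 1:1, reflux
Reagents that add atoms: CuBr2, Br[Cu]Br
Why: Heterogeneous CuBr2 α-bromination of an aryl methyl ketone through its enol stops at the monobromide and spares the electron-rich ring and the benzyl ether.

Step 6
Reactants: 10 1-[4-(benzyloxy)phenyl]-2-bromoethanone
Product: 12 1-[4-(benzyloxy)phenyl]-2-hydroxyethanone, via formate ester 11 (not isolated)
Conditions: HCO2Na (4 equiv), EtOH/H2O 4:1, reflux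
Reagents that add atoms: sodium formate, [Na+].[O-]C=O
Why: SN2 displacement of the phenacyl bromide by formate, followed by hydrolysis of the labile formate ester in the same pot, is the common route to 2-hydroxyacetophenones and avoids the condensations that hydroxide would cause.

Step 7
Reactants: 8 rac-5-(benzyloxy)-2-{[2,4-bis(benzyloxy)-6-bromophenyl](4-methylbenzenesulfonyl)methyl}phenol; 12 1-[4-(benzyloxy)phenyl]-2-hydroxyethanone
Product: 15 (3S,4S)-7-(benzyloxy)-2-[4-(benzyloxy)phenyl]-4-[2,4-bis(benzyloxy)-6-bromophenyl]-3,4-dihydro-2H-chromene-2,3-diol as a mixture of C2 anomers, via o-quinone methide 13 (not isolated), via open keto phenol 14 (not isolated)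
Conditions: (a) 8, Cs2CO3 (1.5 equiv), 4 Å MS, toluene, rt, then filtration under Ar; (b) filtrate added slowly to 12 (1.3 equiv), Et2Zn (20 mol %), ProPhenol [2,6-bis{[2-(hydroxydiphenylmethyl)pyrrolidin-1-yl]methyl}-4-methylphenol, 10 mol %, enantiomer as required for (3S,4S)-15], 4 Å MS, THF/toluene, 0 °C → rt; pH 7 buffer
Reagents that add atoms: none
Why: Proposed new method: solid Cs2CO3 deprotonates the phenol of 8 and the phenoxide expels sulfinate (E1cB), giving 13 as a dry, salt-free solution, which matters because dehydration of 7 itself needs acid and would release one equivalent of water onto a catalyst made from Et2Zn; 13 should persist long enough because its C7 benzyloxy group makes it a vinylogous ester and the two ortho substituents of ring D block dimerisation. The dinuclear zinc complex deprotonates 12 to a chelated enediolate, its second zinc atom binds the carbonyl oxygen of 13, the oxygen-bearing enediolate carbon adds to the methide carbon (C3–C4) with rearomatisation of ring A to give 14, and proton transfer from the next molecule of 12 frees the product, so the catalytic stage forms no by-product. The closest known reaction types are the zinc–ProPhenol aldol, Mannich and Michael additions of 2-hydroxyacetophenones and the catalytic asymmetric conjugate addition–hemiketalisation of 1,3-dicarbonyl donors to o-quinone methides generated in situ; only the pairing of this donor class with this acceptor class is new. Ring C closes by reversible 6-exo-trig addition of the ring A phenoxide oxygen O1 to the ketone carbon C2 of 14, helped by the electron-withdrawing C3 hydroxyl. C4 is fixed by the face of 13 that the ligand pocket leaves open and carries the enantiomeric purity of the whole series, C3 is fixed by the shielded face of the bound enediolate and, as H3 of 14 stays acidic, can still equilibrate to the 3,4-trans diequatorial hemiketal in which the hydroxyl avoids ring D, and C2 forms as an anomeric mixture that step 8 flattens. The step needs attack through carbon rather than oxygen and a methide that is not trapped internally: O-adducts of so stabilised a methide revert whereas the C-adduct is held by aromatisation and ring closure, and ring D carries bromine in place of the styryl arm so that no alkene is at hand for cycloaddition.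

Step 8
Reactants: 15 (3S,4S)-7-(benzyloxy)-2-[4-(benzyloxy)phenyl]-4-[2,4-bis(benzyloxy)-6-bromophenyl]-3,4-dihydro-2H-chromene-2,3-diol
Product: 17 (2R,3S,4S)-7-(benzyloxy)-2-[4-(benzyloxy)phenyl]-4-[2,4-bis(benzyloxy)-6-bromophenyl]-3,4-dihydro-2H-chromen-3-ol, via C2 oxocarbenium ion 16 (not isolated)
Conditions: Et3SiH (5 equiv), BF3·OEt2 (2 equiv), CH2Cl2, −78 → −40 °C; sat. aq NaHCO3 at −40 °C
Reagents that add atoms: none
Why: Ionic silane reduction of a hemiketal, as used to turn 1-aryl pyranose hemiketals into β-C-aryl glycosides: BF3 removes the anomeric hydroxyl to give 16, stabilised by O1 and the para-benzyloxy group of ring B, and hydride enters axially on the half-chair whose C3 hydroxyl and C4 aryl group are pseudo-equatorial, so ring B ends equatorial and trans to the C3 hydroxyl (2R).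

Step 9
Reactants: 18 3,4-bis(benzyloxy)benzaldehyde
Product: 19 1,2-bis(benzyloxy)-4-ethenylbenzene
Conditions: Ph3PCH3Br (1.3 equiv), KOtBu (1.25 equiv), THF, 0 °C → rt
Reagents that add atoms: methyltriphenylphosphonium bromide, C[P+](c1ccccc1)(c1ccccc1)c1ccccc1.[Br-]
Why: Wittig methylenation of a non-enolisable aromatic aldehyde with the unstabilised ylide.

Step 10
Reactants: 17 (2R,3S,4S)-7-(benzyloxy)-2-[4-(benzyloxy)phenyl]-4-[2,4-bis(benzyloxy)-6-bromophenyl]-3,4-dihydro-2H-chromen-3-ol; 19 1,2-bis(benzyloxy)-4-ethenylbenzene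
Product: 20 (2R,3S,4S)-7-(benzyloxy)-2-[4-(benzyloxy)phenyl]-4-{2,4-bis(benzyloxy)-6-[(E)-2-[3,4-bis(benzyloxy)phenyl]ethenyl]phenyl}-3,4-dihydro-2H-chromen-3-ol
Conditions: 19 (1.5 equiv), Pd2(dba)3 (2.5 mol %), P(t-Bu)3·HBF4 (10 mol %), Cy2NMe (2 equiv), 1,4-dioxane, 90 °C
Reagents that add atoms: none
Why: Mizoroki–Heck reaction in which the ring D C–Br bond (meta to both ethers, hence not deactivated) adds oxidatively to zerovalent palladium bearing the bulky electron-rich phosphine, and syn insertion at the terminal carbon of 19 followed by syn β-hydride elimination gives the E-stilbene, while the amine base leaves the C3 hydroxyl and the three stereocentres untouched.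

Step 11
Reactants: 20 (2R,3S,4S)-7-(benzyloxy)-2-[4-(benzyloxy)phenyl]-4-{2,4-bis(benzyloxy)-6-[(E)-2-[3,4-bis(benzyloxy)phenyl]ethenyl]phenyl}-3,4-dihydro-2H-chromen-3-ol
Product: 21 (2R,3S,4S)-4-{2-[(E)-2-(3,4-dihydroxyphenyl)ethenyl]-4,6-dihydroxyphenyl}-2-(4-hydroxyphenyl)-3,4-dihydro-2H-chromene-3,7-diol (CNP0170061.1)
Conditions: BCl3 (1 M in CH2Cl2, 15 equiv), C6HMe5 (20 equiv), CH2Cl2, −78 °C; CHCl3/MeOH quench at −78 °C
Reagents that add atoms: none
Why: Lewis-acid debenzylation with a non-basic cation scavenger, in which BCl3 cleaves the six aryl benzyl ethers at −78 °C and pentamethylbenzene takes up the benzyl cations by Friedel–Crafts alkylation, so the stilbene double bond (which hydrogenolysis would saturate) and the electron-rich rings are spared and no stereocentre is touched.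

## Compound list

1 | 5-bromoresorcinol | Oc1cc(O)cc(Br)c1 | starting material
2 | 1,3-bis(benzyloxy)-5-bromobenzene | Brc1cc(OCc2ccccc2)cc(OCc2ccccc2)c1 | intermediate
3 | 1,5-bis(benzyloxy)-3-bromo-2-iodobenzene | Brc1cc(OCc2ccccc2)cc(OCc2ccccc2)c1I | intermediate
4 | 4-(benzyloxy)-2-hydroxybenzaldehyde | O=Cc1ccc(OCc2ccccc2)cc1O | starting material
5 | [2,4-bis(benzyloxy)-6-bromophenyl]magnesium chloride | Cl[Mg]c1c(Br)cc(OCc2ccccc2)cc1OCc1ccccc1 | intermediate
6 | sodium 5-(benzyloxy)-2-formylphenolate | [Na+].[O-]c1cc(OCc2ccccc2)ccc1C=O | intermediate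
7 | rac-5-(benzyloxy)-2-{[2,4-bis(benzyloxy)-6-bromophenyl](hydroxy)methyl}phenol | Oc1cc(OCc2ccccc2)ccc1C(O)c1c(OCc2ccccc2)cc(OCc2ccccc2)cc1Br | intermediate
8 | rac-5-(benzyloxy)-2-{[2,4-bis(benzyloxy)-6-bromophenyl](4-methylbenzenesulfonyl)methyl}phenol | Cc1ccc(cc1)S(=O)(=O)C(c1ccc(OCc2ccccc2)cc1O)c1c(OCc2ccccc2)cc(OCc2ccccc2)cc1Br | intermediate
9 | 1-[4-(benzyloxy)phenyl]ethanone | CC(=O)c1ccc(OCc2ccccc2)cc1 | starting material
10 | 1-[4-(benzyloxy)phenyl]-2-bromoethanone | O=C(CBr)c1ccc(OCc2ccccc2)cc1 | intermediate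
11 | 2-[4-(benzyloxy)phenyl]-2-oxoethyl formate | O=COCC(=O)c1ccc(OCc2ccccc2)cc1 | intermediate
12 | 1-[4-(benzyloxy)phenyl]-2-hydroxyethanone | O=C(CO)c1ccc(OCc2ccccc2)cc1 | intermediate
13 | (6E)-3-(benzyloxy)-6-{[2,4-bis(benzyloxy)-6-bromophenyl]methylidene}cyclohexa-2,4-dien-1-one | O=C1C=C(OCc2ccccc2)C=C/C1=C\c1c(OCc2ccccc2)cc(OCc2ccccc2)cc1Br | intermediate
14 | (2S,3S)-1-[4-(benzyloxy)phenyl]-3-[4-(benzyloxy)-2-hydroxyphenyl]-3-[2,4-bis(benzyloxy)-6-bromophenyl]-2-hydroxypropan-1-one | Oc1cc(OCc2ccccc2)ccc1[C@@H](c1c(OCc2ccccc2)cc(OCc2ccccc2)cc1Br)[C@H](O)C(=O)c1ccc(OCc2ccccc2)cc1 | intermediate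
15 | (3S,4S)-7-(benzyloxy)-2-[4-(benzyloxy)phenyl]-4-[2,4-bis(benzyloxy)-6-bromophenyl]-3,4-dihydro-2H-chromene-2,3-diol (C2 anomers) | OC1(c2ccc(OCc3ccccc3)cc2)Oc2cc(OCc3ccccc3)ccc2[C@@H](c2c(OCc3ccccc3)cc(OCc3ccccc3)cc2Br)[C@@H]1O | intermediate
16 | (3S,4S)-7-(benzyloxy)-2-[4-(benzyloxy)phenyl]-4-[2,4-bis(benzyloxy)-6-bromophenyl]-3-hydroxy-3,4-dihydrochromenylium | C1(c2ccc(OCc3ccccc3)cc2)=[O+]c2cc(OCc3ccccc3)ccc2[C@@H](c2c(OCc3ccccc3)cc(OCc3ccccc3)cc2Br)[C@@H]1O | intermediate
17 | (2R,3S,4S)-7-(benzyloxy)-2-[4-(benzyloxy)phenyl]-4-[2,4-bis(benzyloxy)-6-bromophenyl]-3,4-dihydro-2H-chromen-3-ol | c1ccccc1COc1ccc([C@H]2Oc3cc(OCc4ccccc4)ccc3[C@@H](c3c(OCc4ccccc4)cc(OCc4ccccc4)cc3Br)[C@@H]2O)cc1 | intermediate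
18 | 3,4-bis(benzyloxy)benzaldehyde | O=Cc1ccc(OCc2ccccc2)c(OCc2ccccc2)c1 | starting material
19 | 1,2-bis(benzyloxy)-4-ethenylbenzene | C=Cc1ccc(OCc2ccccc2)c(OCc2ccccc2)c1 | intermediate
20 | (2R,3S,4S)-7-(benzyloxy)-2-[4-(benzyloxy)phenyl]-4-{2,4-bis(benzyloxy)-6-[(E)-2-[3,4-bis(benzyloxy)phenyl]ethenyl]phenyl}-3,4-dihydro-2H-chromen-3-ol | c1ccccc1COc1ccc([C@H]2Oc3cc(OCc4ccccc4)ccc3[C@@H](c3c(OCc4ccccc4)cc(OCc4ccccc4)cc3/C=C/c3ccc(OCc4ccccc4)c(OCc4ccccc4)c3)[C@@H]2O)cc1 | intermediate
21 | (2R,3S,4S)-4-{2-[(E)-2-(3,4-dihydroxyphenyl)ethenyl]-4,6-dihydroxyphenyl}-2-(4-hydroxyphenyl)-3,4-dihydro-2H-chromene-3,7-diol | Oc1ccc([C@H]2Oc3cc(O)ccc3[C@@H](c3c(O)cc(O)cc3/C=C/c3ccc(O)c(O)c3)[C@@H]2O)cc1 | target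

## Step count and risks

Total step count: 11. Longest linear sequence: 8 steps (1, 2, 3, 4, 7, 8, 10, 11).

**Step 7.**
- **What may go wrong:** the crowded and strongly stabilised methide may take up the zinc enediolate too slowly, or it may decay before it is consumed. Its two faces may also be poorly discriminated, and retro-addition under the basic catalyst may erode the selectivity that is reached.
- **Scope of the fallback:** it sets out from 8 and 9 and comes back to the route at 17, so it replaces steps 7 and 8. The C3 oxygen is no longer brought in by the donor but is added after ring closure.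
- **Donor:** ketone 9 is acylated with NaH and dimethyl carbonate to methyl 3-[4-(benzyloxy)phenyl]-3-oxopropanoate F1. Cold LiOH saponifies it to 3-[4-(benzyloxy)phenyl]-3-oxopropanoic acid F2.
- **Asymmetric addition:** sulfone 8 and F2 are combined under a chiral bifunctional tertiary-amine squaramide with Na2CO3 as stoichiometric base. This is the established decarboxylative addition of β-keto acids to o-quinone methides released from 2-(sulfonylmethyl)phenols. The catalyst enantiomer is chosen for 4S, and the product should be (4S)-7-(benzyloxy)-2-[4-(benzyloxy)phenyl]-4-[2,4-bis(benzyloxy)-6-bromophenyl]-3,4-dihydro-2H-chromen-2-ol F3.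
- **Dehydration:** catalytic p-TsOH in toluene dehydrates it to (4S)-7-(benzyloxy)-2-[4-(benzyloxy)phenyl]-4-[2,4-bis(benzyloxy)-6-bromophenyl]-4H-chromene F4.
- **Hydroboration:** BH3·THF followed by NaOH/H2O2 is a known way from flav-2-enes to 2,3-trans-flavan-3-ols. Boron goes to C3 and hydrogen to C2 on the face opposite ring D, which gives 17 with the 2,3-trans-3,4-trans arrangement.

**Step 8.**
- **What may go wrong:** proton loss from C3 of the cation may compete with hydride transfer, and hydride may choose between the faces of C2 poorly. Renewed ionisation of the fresh C2–O1 bond may also lead to a second hydride transfer.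
- **Scope of the fallback:** it sets out from 15 and comes back at 17. Ring C is reopened and closed again at the alcohol oxidation level.
- **Reduction:** NaBH4 in THF/MeOH at 0 °C reduces the open form in equilibrium with 15. This gives (2S,3S)-1-[4-(benzyloxy)phenyl]-3-[4-(benzyloxy)-2-hydroxyphenyl]-3-[2,4-bis(benzyloxy)-6-bromophenyl]propane-1,2-diol F5 as C1 epimers.
- **Cyclisation:** HC(OEt)3 and PPTS in 1,2-dichloroethane at 55 °C convert the diol into a cyclic orthoformate, which ionises at the para-benzyloxybenzylic carbon. The phenol then closes the ring under these reversible, stereoconvergent conditions, which are known from flavan-3-ol syntheses. The product should be the all-equatorial (2R,3S,4S)-7-(benzyloxy)-2-[4-(benzyloxy)phenyl]-4-[2,4-bis(benzyloxy)-6-bromophenyl]-3,4-dihydro-2H-chromen-3-yl formate F6.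
- **Return to the route:** K2CO3 in MeOH/THF removes the formate and gives 17.

**Step 11.**
- **What may go wrong:** the six-fold cleavage may stall, and protonation of the electron-rich stilbene may start cationic cyclisation or oligomerisation. Lewis-acid opening of ring C at C2–O1 may also epimerise C2.
- **Scope of the fallback:** it sets out from 17 and comes back at 21. The benzyl groups are exchanged for acetyl groups before any alkene is present, so the last step becomes a mild solvolysis.
- **Protecting-group exchange:** BCl3/C6HMe5 at −78 °C converts 17 into (2R,3S,4S)-4-(2-bromo-4,6-dihydroxyphenyl)-2-(4-hydroxyphenyl)-3,4-dihydro-2H-chromene-3,7-diol F7. Ac2O/pyridine then gives the pentaacetate of this bromide F8.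
- **Styrene partner:** caffeic acid is decarboxylated by heating with Et3N in DMF to 4-ethenylbenzene-1,2-diol F9, which is acetylated to 4-ethenyl-1,2-phenylene diacetate F10.
- **Coupling and release:** Heck coupling of F8 with F10 (Pd(OAc)2, P(o-tol)3, Et3N, DMF, 90 °C) follows the known acetoxystyrene route to hydroxystilbenes and gives the heptaacetate of the target F11. K2CO3 in degassed MeOH at 0 °C followed by mild acidification releases 21.

## Further compounds

F1 | step 7 | methyl 3-[4-(benzyloxy)phenyl]-3-oxopropanoate | COC(=O)CC(=O)c1ccc(OCc2ccccc2)cc1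
F2 | step 7 | 3-[4-(benzyloxy)phenyl]-3-oxopropanoic acid | OC(=O)CC(=O)c1ccc(OCc2ccccc2)cc1
F3 | step 7 | (4S)-7-(benzyloxy)-2-[4-(benzyloxy)phenyl]-4-[2,4-bis(benzyloxy)-6-bromophenyl]-3,4-dihydro-2H-chromen-2-ol (C2 anomers) | OC1(c2ccc(OCc3ccccc3)cc2)Oc2cc(OCc3ccccc3)ccc2[C@@H](c2c(OCc3ccccc3)cc(OCc3ccccc3)cc2Br)C1
F4 | step 7 | (4S)-7-(benzyloxy)-2-[4-(benzyloxy)phenyl]-4-[2,4-bis(benzyloxy)-6-bromophenyl]-4H-chromene | C1(c2ccc(OCc3ccccc3)cc2)Oc2cc(OCc3ccccc3)ccc2[C@@H](c2c(OCc3ccccc3)cc(OCc3ccccc3)cc2Br)C=1
F5 | step 8 | (2S,3S)-1-[4-(benzyloxy)phenyl]-3-[4-(benzyloxy)-2-hydroxyphenyl]-3-[2,4-bis(benzyloxy)-6-bromophenyl]propane-1,2-diol (C1 epimers) | Oc1cc(OCc2ccccc2)ccc1[C@@H](c1c(OCc2ccccc2)cc(OCc2ccccc2)cc1Br)[C@H](O)C(O)c1ccc(OCc2ccccc2)cc1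
F6 | step 8 | (2R,3S,4S)-7-(benzyloxy)-2-[4-(benzyloxy)phenyl]-4-[2,4-bis(benzyloxy)-6-bromophenyl]-3,4-dihydro-2H-chromen-3-yl formate | c1ccccc1COc1ccc([C@H]2Oc3cc(OCc4ccccc4)ccc3[C@@H](c3c(OCc4ccccc4)cc(OCc4ccccc4)cc3Br)[C@@H]2OC=O)cc1
F7 | step 11 | (2R,3S,4S)-4-(2-bromo-4,6-dihydroxyphenyl)-2-(4-hydroxyphenyl)-3,4-dihydro-2H-chromene-3,7-diol | Oc1ccc([C@H]2Oc3cc(O)ccc3[C@@H](c3c(O)cc(O)cc3Br)[C@@H]2O)cc1
F8 | step 11 | pentaacetate of F7 | CC(=O)Oc1ccc([C@H]2Oc3cc(OC(C)=O)ccc3[C@@H](c3c(OC(C)=O)cc(OC(C)=O)cc3Br)[C@@H]2OC(C)=O)cc1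
F9 | step 11 | 4-ethenylbenzene-1,2-diol | C=Cc1ccc(O)c(O)c1
F10 | step 11 | 4-ethenyl-1,2-phenylene diacetate | C=Cc1ccc(OC(C)=O)c(OC(C)=O)c1
F11 | step 11 | heptaacetate of 21 | CC(=O)Oc1ccc([C@H]2Oc3cc(OC(C)=O)ccc3[C@@H](c3c(OC(C)=O)cc(OC(C)=O)cc3/C=C/c3ccc(OC(C)=O)c(OC(C)=O)c3)[C@@H]2OC(C)=O)cc1
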